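**Retrosynthetic overview** (labdane numbering: ring A = C1–C5 and C10, ring B = C5–C10, side chain C11–C16)
1. The C9–C11 bond is cut last: Negishi union of a ring A/B enol triflate (C8=C9) with a C11–C15 alkylzinc whose C13 carbinol comes from (R)-linalool.
2. The equatorial C3 bromide is traced to a C3 ketone (enol triflate, bromoalkene, axial hydrogen-atom delivery) and the trans C5–H to a C5=C6 alkene.
3. Ring A is then opened at C2–C3 and C4–C5 in one stroke: a 2-bromoisobutyrate (C3, C4 and both C4 methyls), lent as an ester to the C9 oxygen of ring B, is joined to C5 by a samarium Reformatsky aldol and cut loose from oxygen by the C2 organosamarium.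
4. Enabling feature: in ring B the quaternary C10 sits between C5 and C9; C9 is sp2 in the target, so an oxygen there is traceless, it lies 1,3 to the C5 carbonyl, and in the precursor it is cis to the C1–C2 arm on C10.
5. Order of rings: ring B is bought (2-methylcyclohexane-1,3-dione, C10 set by yeast desymmetrization), then a temporary lactone ring, then ring A; the side chain is joined last.

Key step: step 6

Remark: the SMILES is read as 3R,5S,10R,13R; commercial (R)-(−)-linalool is taken as enantiopure.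

**Step 1**
Reactants: 1 2-methylcyclohexane-1,3-dione
Product: 2 2-methyl-2-(prop-2-en-1-yl)cyclohexane-1,3-dione
Conditions: allyl bromide, NaOH (1 M aq.), rt → 50 °C
Reagents that add atoms: allyl bromide, C=CCBr
Why: C-alkylation of the stabilized enolate of a cyclic 1,3-diketone with an allylic halide should build the prochiral quaternary C10.

**Step 2**
Reactants: 2 2-methyl-2-(prop-2-en-1-yl)cyclohexane-1,3-dione
Product: 3 (2S,3S)-3-hydroxy-2-methyl-2-(prop-2-en-1-yl)cyclohexan-1-one
Conditions: baker's yeast (Saccharomyces cerevisiae), sucrose, H2O, 30 °C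
Reagents that add atoms: none
Why: Enzymatic reduction of one of the two enantiotopic carbonyls (desymmetrization of a 2,2-disubstituted 1,3-dione) should set C10 and the C9 carbinol under enzyme control, with the hydroxyl cis to the allyl arm.

**Step 3**
Reactants: 3 (2S,3S)-3-hydroxy-2-methyl-2-(prop-2-en-1-yl)cyclohexan-1-one
Product: 4 (1S,2S)-2-methyl-3-oxo-2-(prop-2-en-1-yl)cyclohexyl 2-bromo-2-methylpropanoate
Conditions: 2-bromo-2-methylpropanoyl bromide, pyridine, DMAP (cat.), CH2Cl2, 0 °C → rt
Reagents that add atoms: 2-bromo-2-methylpropanoyl bromide, CC(C)(Br)C(=O)Br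
Why: Esterification with an acyl bromide under DMAP catalysis hangs the C3–C4 unit with both C4 methyls on the C9 oxygen and touches no stereocentre.

**Step 4**
Reactants: 4 (1S,2S)-2-methyl-3-oxo-2-(prop-2-en-1-yl)cyclohexyl 2-bromo-2-methylpropanoate
Product: 6 (1S,2S)-2-(2-hydroxyethyl)-2-methyl-3-oxocyclohexyl 2-bromo-2-methylpropanoate, via keto aldehyde 5 (not isolated)
Conditions: O3, CH2Cl2/MeOH, −78 °C; Me2S; then NaBH(OAc)3, AcOH, 0 °C → rt
Reagents that add atoms: ozone, [O-][O+]=O
Why: Ozonolysis of the terminal alkene removes one carbon, and NaBH(OAc)3 reduces the aldehyde but not the hindered ketone or the ester, so the C1–C2 arm should emerge as a primary alcohol.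

**Step 5**
Reactants: 6 (1S,2S)-2-(2-hydroxyethyl)-2-methyl-3-oxocyclohexyl 2-bromo-2-methylpropanoate
Product: 7 (1S,2S)-2-(2-iodoethyl)-2-methyl-3-oxocyclohexyl 2-bromo-2-methylpropanoate
Conditions: I2, PPh3, imidazole, CH2Cl2, 0 °C → rt
Reagents that add atoms: iodine, II
Why: Appel-type iodination of the primary alcohol should leave ketone, ester and tertiary bromide untouched.

**Step 6**
Reactants: 7 (1S,2S)-2-(2-iodoethyl)-2-methyl-3-oxocyclohexyl 2-bromo-2-methylpropanoate
Product: 10 (4aS,5S,8aS)-5,8a-dihydroxy-1,1,4a-trimethyloctahydronaphthalen-2(1H)-one, via bridged hydroxy lactone 8 (not isolated), via caged hemiketal 9 (not isolated)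
Conditions: SmI2 (2.2 equiv), THF, −78 °C; then SmI2 (2.5 equiv), HMPA, −78 → 0 °C; aq. NH4Cl
Reagents that add atoms: none
Why: SmI2 first cleaves the tertiary C–Br bond to a samarium enolate whose C4 adds to the C5 ketone (intramolecular Reformatsky aldol, 6-exo-trig on C=O) and closes the temporary six-membered lactone 8; once HMPA is added the primary C–I bond is reduced to an alkylsamarium whose C2 adds to the lactone carbonyl C3 (6-exo-trig), closing ring A as the caged hemiketal 9, which opens on work-up to ketone 10 and hands the C9 oxygen back. The closest known reactions are the SmI2-promoted intramolecular Reformatsky reaction of 3-(2-bromoacyloxy) ketones and the SmI2-promoted intramolecular nucleophilic acyl substitution of iodoalkyl lactones, here run in sequence in one flask. The new stereocentre C5 is set by the ester tether, which can deliver C4 only to the face of the C5 carbonyl cis to the C9 oxygen; this centre is erased in steps 8 and 9, so nothing depends on it. The step needs the order C–Br before C–I before C=O, which the reduction potentials give (the 2-bromo ester reacts at −78 °C without HMPA, the iodide only with HMPA, the lactone carbonyl not at all), and it needs C2 to reach C3, which the cis relation of the C9 oxygen and the C10 iodoethyl arm from step 2 secures. Over-reduction of the new C3 ketone should not occur because it stays masked as the samarium hemiketalate of 9 until work-up. C4 carries no hydrogen, so neither enolate equilibration nor proton transfer can compete.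

**Step 7**
Reactants: 10 (4aS,5S,8aS)-5,8a-dihydroxy-1,1,4a-trimethyloctahydronaphthalen-2(1H)-one
Product: 11 (4aS,5S,8aS)-8a-hydroxy-1,1,4a-trimethyl-5-[(triethylsilyl)oxy]octahydronaphthalen-2(1H)-one
Conditions: Et3SiCl, imidazole, DMAP (cat.), DMF, 0 °C → rt
Reagents that add atoms: chlorotriethylsilane, CC[Si](Cl)(CC)CC
Why: Silylation should take only the secondary C9 hydroxyl, because the tertiary C5 hydroxyl lies between two quaternary carbons.

**Step 8**
Reactants: 11 (4aS,5S,8aS)-8a-hydroxy-1,1,4a-trimethyl-5-[(triethylsilyl)oxy]octahydronaphthalen-2(1H)-one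
Product: 12 (4aR,5S)-1,1,4a-trimethyl-5-[(triethylsilyl)oxy]-3,4,4a,5,6,7-hexahydronaphthalen-2(1H)-one
Conditions: SOCl2, pyridine, CH2Cl2, −20 → 0 °C
Reagents that add atoms: none
Why: Dehydration of the tertiary alcohol through its chlorosulfite (E2 with pyridine) can only give the C5=C6 alkene, since C4 and C10 carry no hydrogen, and it erases the C5 centre of step 6.

**Step 9**
Reactants: 12 (4aR,5S)-1,1,4a-trimethyl-5-[(triethylsilyl)oxy]-3,4,4a,5,6,7-hexahydronaphthalen-2(1H)-one
Product: 13 (4aR,5S,8aS)-1,1,4a-trimethyl-5-[(triethylsilyl)oxy]octahydronaphthalen-2(1H)-one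
Conditions: Mn(dpm)3 (10 mol %; dpm = 2,2,6,6-tetramethylheptane-3,5-dionate), PhSiH3, t-BuOOH, i-PrOH, rt
Reagents that add atoms: none
Why: Metal-hydride hydrogen atom transfer hydrogenation puts H• on C6, and the tertiary C5 radical should take its hydrogen axially, anti to the angular C10 methyl, which gives the more stable trans-fused decalin and sets C5.

**Step 10**
Reactants: 13 (4aR,5S,8aS)-1,1,4a-trimethyl-5-[(triethylsilyl)oxy]octahydronaphthalen-2(1H)-one
Product: 14 (4aR,5S,8aS)-1,1,4a-trimethyl-5-[(triethylsilyl)oxy]-1,4,4a,5,6,7,8,8a-octahydronaphthalen-2-yl trifluoromethanesulfonate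
Conditions: KN(SiMe3)2, THF, −78 °C; PhNTf2, −78 → 0 °C
Reagents that add atoms: N-phenylbis(trifluoromethanesulfonimide), O=S(=O)(N(c1ccccc1)S(=O)(=O)C(F)(F)F)C(F)(F)F
Why: Enolization can only occur toward C2 (C4 is quaternary), and O-sulfonylation of the potassium enolate should give the C2=C3 enol triflate.

**Step 11**
Reactants: 14 (4aR,5S,8aS)-1,1,4a-trimethyl-5-[(triethylsilyl)oxy]-1,4,4a,5,6,7,8,8a-octahydronaphthalen-2-yl trifluoromethanesulfonate
Product: 15 (4aR,5S,8aS)-2-bromo-1,1,4a-trimethyl-5-[(triethylsilyl)oxy]-1,4,4a,5,6,7,8,8a-octahydronaphthalene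
Conditions: [Cp*Ru(MeCN)3]OTf (5 mol %), LiBr, 1,3-dimethylimidazolidin-2-one, 100 °C
Reagents that add atoms: lithium bromide, [Li+].[Br-]
Why: Ruthenium-catalysed triflate–bromide exchange at an alkenyl triflate should give the bromoalkene without a carbocation at the neopentyl C3, so no methyl shift can occur.

**Step 12**
Reactants: 15 (4aR,5S,8aS)-2-bromo-1,1,4a-trimethyl-5-[(triethylsilyl)oxy]-1,4,4a,5,6,7,8,8a-octahydronaphthalene
Product: 16 (2R,4aR,5S,8aS)-2-bromo-1,1,4a-trimethyl-5-[(triethylsilyl)oxy]decahydronaphthalene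
Conditions: Mn(dpm)3 (10 mol %), PhSiH3, t-BuOOH, i-PrOH, rt
Reagents that add atoms: none
Why: In this hydrogen atom transfer hydrogenation of a bromoalkene, H• adds to C2 and the α-bromo radical at C3 should take its hydrogen axially (syn to the axial hydrogens on C1 and C5, anti to the axial methyls on C4 and C10), which sets C3 with bromine equatorial; the C5=C6 alkene was removed in step 9 so that no homoallyl radical rearrangement is open.

**Step 13**
Reactants: 16 (2R,4aR,5S,8aS)-2-bromo-1,1,4a-trimethyl-5-[(triethylsilyl)oxy]decahydronaphthalene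
Product: 17 (4aS,6R,8aR)-6-bromo-5,5,8a-trimethyloctahydronaphthalen-1(2H)-one
Conditions: CrO3, H2SO4 (aq.), acetone, 0 °C
Reagents that add atoms: none
Why: Under Jones oxidation the acid cleaves the triethylsilyl ether and the freed secondary alcohol is oxidized to the C9 ketone in the same flask, while the bromide and the ring fusion are inert.

**Step 14**
Reactants: 17 (4aS,6R,8aR)-6-bromo-5,5,8a-trimethyloctahydronaphthalen-1(2H)-one
Product: 18 (4aS,6R,8aR)-6-bromo-2,5,5,8a-tetramethyloctahydronaphthalen-1(2H)-one (mixture of epimers at the new methyl-bearing carbon)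
Conditions: LiN(i-Pr)2, THF, −78 °C; MeI, −78 → −20 °C
Reagents that add atoms: iodomethane, CI
Why: The lithium enolate can form only toward C8 (C10 is quaternary) and enolate alkylation installs the C8 methyl; the C8 configuration is irrelevant because C8 becomes sp2.

**Step 15**
Reactants: 18 (4aS,6R,8aR)-6-bromo-2,5,5,8a-tetramethyloctahydronaphthalen-1(2H)-one
Product: 19 (4aS,6R,8aR)-6-bromo-2,5,5,8a-tetramethyl-3,4,4a,5,6,7,8,8a-octahydronaphthalen-1-yl trifluoromethanesulfonate
Conditions: KN(SiMe3)2, THF, −78 → 0 °C; N-(5-chloropyridin-2-yl)triflimide, −78 °C → rt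
Reagents that add atoms: N-(5-chloropyridin-2-yl)bis(trifluoromethanesulfonimide), O=S(=O)(N(c1ccc(Cl)cn1)S(=O)(=O)C(F)(F)F)C(F)(F)F
Why: A second deprotonation at C8 gives the only possible, fully substituted enolate, and O-triflation (as for 2,2,6-trimethylcyclohexanone) fixes the tetrasubstituted C8=C9 alkene; the equatorial neopentyl bromide has no antiperiplanar hydrogen for E2.

**Step 16**
Reactants: 20 (R)-(−)-linalool, (3R)-3,7-dimethylocta-1,6-dien-3-ol
Product: 21 triethyl{[(3R)-3,7-dimethylocta-1,6-dien-3-yl]oxy}silane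
Conditions: Et3SiOTf, 2,6-lutidine, CH2Cl2, −78 → 0 °C
Reagents that add atoms: triethylsilyl trifluoromethanesulfonate, CC[Si](CC)(CC)OS(=O)(=O)C(F)(F)F
Why: Silylation of the tertiary allylic alcohol under buffered conditions avoids allylic transposition and keeps the C13 configuration from the chiral pool.

**Step 17**
Reactants: 21 triethyl{[(3R)-3,7-dimethylocta-1,6-dien-3-yl]oxy}silane
Product: 22 (4R)-4-methyl-4-[(triethylsilyl)oxy]hex-5-enal
Conditions: O3 (1 equiv), pyridine (cat.), CH2Cl2, −78 °C; Me2S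
Reagents that add atoms: ozone, [O-][O+]=O
Why: In this chemoselective ozonolysis with reductive work-up, ozone should attack the electron-rich trisubstituted alkene far faster than the vinyl group next to the oxygenated quaternary carbon.

**Step 18**
Reactants: 22 (4R)-4-methyl-4-[(triethylsilyl)oxy]hex-5-enal
Product: 23 (4R)-4-methyl-4-[(triethylsilyl)oxy]hex-5-enoic acid
Conditions: NaClO2, NaH2PO4, 2-methylbut-2-ene, t-BuOH/H2O, 0 °C → rt
Reagents that add atoms: sodium chlorite, [Na+].[O-]Cl=O
Why: Pinnick oxidation with a chlorine scavenger should convert the aldehyde to the acid without touching the vinyl group or the silyl ether.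

**Step 19**
Reactants: 23 (4R)-4-methyl-4-[(triethylsilyl)oxy]hex-5-enoic acid
Product: 25 triethyl{[(3R)-5-iodo-3-methylpent-1-en-3-yl]oxy}silane, via thiohydroxamate ester 24 (not isolated)
Conditions: 1-hydroxypyridine-2(1H)-thione, DCC, DMAP (cat.), CH2Cl2, 0 °C, dark; then CHI3, hν (tungsten lamp), rt
Reagents that add atoms: iodoform, IC(I)I
Why: In this Barton decarboxylation the thiohydroxamate ester fragments under light to the primary C11 radical, which abstracts iodine from iodoform; loss of CO2 removes the one carbon that linalool has too many, and the radical has only 4-exo or 5-endo paths to the vinyl group, so it should not cyclize.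

**Step 20**
Reactants: 25 triethyl{[(3R)-5-iodo-3-methylpent-1-en-3-yl]oxy}silane; 19 (4aS,6R,8aR)-6-bromo-2,5,5,8a-tetramethyl-3,4,4a,5,6,7,8,8a-octahydronaphthalen-1-yl trifluoromethanesulfonate
Product: 27 triethyl({(3R)-5-[(4aS,6R,8aR)-6-bromo-2,5,5,8a-tetramethyl-3,4,4a,5,6,7,8,8a-octahydronaphthalen-1-yl]-3-methylpent-1-en-3-yl}oxy)silane, via alkylzinc iodide 26 (not isolated)
Conditions: 25, Zn dust, LiCl, THF, 40 °C; then 19, Pd(dppf)Cl2 (5 mol %), THF/NMP, 60 °C
Reagents that add atoms: none
Why: In this Negishi coupling, zinc insertion into the primary iodide and palladium-catalysed sp3–sp2 coupling with the enol triflate (as for 2,6,6-trimethylcyclohexenyl triflates) should form C9–C11 and fix the tetrasubstituted alkene; zerovalent palladium with dppf does not insert into the secondary neopentyl bromide.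

**Step 21**
Reactants: 27 triethyl({(3R)-5-[(4aS,6R,8aR)-6-bromo-2,5,5,8a-tetramethyl-3,4,4a,5,6,7,8,8a-octahydronaphthalen-1-yl]-3-methylpent-1-en-3-yl}oxy)silane
Product: 28 (3R)-5-[(4aS,6R,8aR)-6-bromo-2,5,5,8a-tetramethyl-3,4,4a,5,6,7,8,8a-octahydronaphthalen-1-yl]-3-methylpent-1-en-3-ol
Conditions: Bu4NF, THF, 0 °C → rt
Reagents that add atoms: none
Why: Fluoride-induced desilylation is non-acidic, so the tertiary allylic alcohol should not ionize and the equatorial bromide should not eliminate.

**Compound list**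
1 | 2-methylcyclohexane-1,3-dione | CC1C(=O)CCCC1=O | starting material
2 | 2-methyl-2-(prop-2-en-1-yl)cyclohexane-1,3-dione | C=CCC1(C)C(=O)CCCC1=O | intermediate
3 | (2S,3S)-3-hydroxy-2-methyl-2-(prop-2-en-1-yl)cyclohexan-1-one | C=CC[C@]1(C)C(=O)CCC[C@@H]1O | intermediate
4 | (1S,2S)-2-methyl-3-oxo-2-(prop-2-en-1-yl)cyclohexyl 2-bromo-2-methylpropanoate | C=CC[C@]1(C)C(=O)CCC[C@@H]1OC(=O)C(C)(C)Br | intermediate
5 | (1S,2S)-2-methyl-3-oxo-2-(2-oxoethyl)cyclohexyl 2-bromo-2-methylpropanoate (not isolated) | O=CC[C@]1(C)C(=O)CCC[C@@H]1OC(=O)C(C)(C)Br | intermediate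
6 | (1S,2S)-2-(2-hydroxyethyl)-2-methyl-3-oxocyclohexyl 2-bromo-2-methylpropanoate | OCC[C@]1(C)C(=O)CCC[C@@H]1OC(=O)C(C)(C)Br | intermediate
7 | (1S,2S)-2-(2-iodoethyl)-2-methyl-3-oxocyclohexyl 2-bromo-2-methylpropanoate | ICC[C@]1(C)C(=O)CCC[C@@H]1OC(=O)C(C)(C)Br | intermediate
8 | (1S,5S,9S)-5-hydroxy-9-(2-iodoethyl)-4,4,9-trimethyl-2-oxabicyclo[3.3.1]nonan-3-one (not isolated; present as its samarium alkoxide, drawn neutral) | ICC[C@]1(C)[C@@]2(O)CCC[C@@H]1OC(=O)C2(C)C | intermediate
9 | caged hemiketal of 10: the C3 carbonyl closed onto the C9 oxygen as a 2-oxabicyclo[2.2.2]octane bridge (not isolated; present as its samarium alkoxide, drawn neutral) | CC1(C)[C@]2(O)CC[C@@]3(C)[C@@H](O2)CCC[C@@]13O | intermediate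
10 | (4aS,5S,8aS)-5,8a-dihydroxy-1,1,4a-trimethyloctahydronaphthalen-2(1H)-one | CC1(C)C(=O)CC[C@@]2(C)[C@@H](O)CCC[C@@]12O | intermediate
11 | (4aS,5S,8aS)-8a-hydroxy-1,1,4a-trimethyl-5-[(triethylsilyl)oxy]octahydronaphthalen-2(1H)-one | CC1(C)C(=O)CC[C@@]2(C)[C@@H](O[Si](CC)(CC)CC)CCC[C@@]12O | intermediate
12 | (4aR,5S)-1,1,4a-trimethyl-5-[(triethylsilyl)oxy]-3,4,4a,5,6,7-hexahydronaphthalen-2(1H)-one | CC1(C)C(=O)CC[C@@]2(C)[C@@H](O[Si](CC)(CC)CC)CCC=C12 | intermediate
13 | (4aR,5S,8aS)-1,1,4a-trimethyl-5-[(triethylsilyl)oxy]octahydronaphthalen-2(1H)-one | CC1(C)C(=O)CC[C@@]2(C)[C@@H](O[Si](CC)(CC)CC)CCC[C@H]12 | intermediate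
14 | (4aR,5S,8aS)-1,1,4a-trimethyl-5-[(triethylsilyl)oxy]-1,4,4a,5,6,7,8,8a-octahydronaphthalen-2-yl trifluoromethanesulfonate | CC1(C)C(OS(=O)(=O)C(F)(F)F)=CC[C@@]2(C)[C@@H](O[Si](CC)(CC)CC)CCC[C@H]12 | intermediate
15 | (4aR,5S,8aS)-2-bromo-1,1,4a-trimethyl-5-[(triethylsilyl)oxy]-1,4,4a,5,6,7,8,8a-octahydronaphthalene | CC1(C)C(Br)=CC[C@@]2(C)[C@@H](O[Si](CC)(CC)CC)CCC[C@H]12 | intermediate
16 | (2R,4aR,5S,8aS)-2-bromo-1,1,4a-trimethyl-5-[(triethylsilyl)oxy]decahydronaphthalene | CC1(C)[C@H](Br)CC[C@@]2(C)[C@@H](O[Si](CC)(CC)CC)CCC[C@H]12 | intermediate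
17 | (4aS,6R,8aR)-6-bromo-5,5,8a-trimethyloctahydronaphthalen-1(2H)-one | CC1(C)[C@H](Br)CC[C@@]2(C)C(=O)CCC[C@H]12 | intermediate
18 | (4aS,6R,8aR)-6-bromo-2,5,5,8a-tetramethyloctahydronaphthalen-1(2H)-one (epimer mixture at the methyl-bearing carbon next to the carbonyl) | CC1(C)[C@H](Br)CC[C@@]2(C)C(=O)C(C)CC[C@H]12 | intermediate
19 | (4aS,6R,8aR)-6-bromo-2,5,5,8a-tetramethyl-3,4,4a,5,6,7,8,8a-octahydronaphthalen-1-yl trifluoromethanesulfonate | CC1(C)[C@H](Br)CC[C@@]2(C)C(OS(=O)(=O)C(F)(F)F)=C(C)CC[C@H]12 | intermediate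
20 | (R)-(−)-linalool, (3R)-3,7-dimethylocta-1,6-dien-3-ol | C=C[C@](C)(O)CCC=C(C)C | starting material
21 | triethyl{[(3R)-3,7-dimethylocta-1,6-dien-3-yl]oxy}silane | C=C[C@](C)(O[Si](CC)(CC)CC)CCC=C(C)C | intermediate
22 | (4R)-4-methyl-4-[(triethylsilyl)oxy]hex-5-enal | C=C[C@](C)(O[Si](CC)(CC)CC)CCC=O | intermediate
23 | (4R)-4-methyl-4-[(triethylsilyl)oxy]hex-5-enoic acid | C=C[C@](C)(O[Si](CC)(CC)CC)CCC(=O)O | intermediate
24 | 2-thioxopyridin-1(2H)-yl (4R)-4-methyl-4-[(triethylsilyl)oxy]hex-5-enoate (not isolated) | C=C[C@](C)(O[Si](CC)(CC)CC)CCC(=O)ON1C=CC=CC1=S | intermediate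
25 | triethyl{[(3R)-5-iodo-3-methylpent-1-en-3-yl]oxy}silane | C=C[C@](C)(O[Si](CC)(CC)CC)CCI | intermediate
26 | {(3R)-3-methyl-3-[(triethylsilyl)oxy]pent-4-en-1-yl}zinc iodide (not isolated) | C=C[C@](C)(O[Si](CC)(CC)CC)CC[Zn]I | intermediate
27 | triethyl({(3R)-5-[(4aS,6R,8aR)-6-bromo-2,5,5,8a-tetramethyl-3,4,4a,5,6,7,8,8a-octahydronaphthalen-1-yl]-3-methylpent-1-en-3-yl}oxy)silane | C=C[C@](C)(O[Si](CC)(CC)CC)CCC1=C(C)CC[C@@H]2C(C)(C)[C@H](Br)CC[C@@]12C | intermediate
28 | (3R)-5-[(4aS,6R,8aR)-6-bromo-2,5,5,8a-tetramethyl-3,4,4a,5,6,7,8,8a-octahydronaphthalen-1-yl]-3-methylpent-1-en-3-ol | C=C[C@](C)(O)CCC1=C(C)CC[C@@H]2C(C)(C)[C@H](Br)CC[C@@]12C | target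

**Step count and risk**
Total step count: 21 (15 steps to triflate 19, 4 steps to iodide 25, 2 steps of union and deprotection).
Longest linear sequence: 17 steps (steps 1–15, 20 and 21).

The three steps most likely to fail:

Step 6 (key step). The two reductions may not stay in order. The primary radical from the iodide may take a hydrogen atom from THF before it is reduced to the organosamarium, or the iodide may be reduced before the aldol closure onto the hindered C5 ketone is complete, so that ring A does not close. The fallback sets out from 7 and makes the two bonds in separate polar steps. A zinc Reformatsky reaction (activated Zn, THF, reflux) should give lactone 8, now isolated. Its tertiary hydroxyl is capped (Me3SiOTf, 2,6-lutidine, CH2Cl2) to give (1S,5S,9S)-9-(2-iodoethyl)-4,4,9-trimethyl-5-[(trimethylsilyl)oxy]-2-oxabicyclo[3.3.1]nonan-3-one F1. Iodine–lithium exchange (t-BuLi, Et2O/pentane, −100 °C) and intramolecular acyl substitution at the lactone carbonyl, then dilute aqueous HCl to remove the silyl group, should bring the route back at 10.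

Step 12. Bromine may be lost by halogen abstraction under the silane conditions, or the hindered C2=C3 bond may take up the hydrogen atom too slowly. The fallback sets out from 13 and reaches the same α-bromo radical by bromine abstraction instead of hydrogen addition. Hydrazine hydrate (EtOH, reflux) should give (4aR,5S,8aR)-1,1,4a-trimethyl-5-[(triethylsilyl)oxy]octahydronaphthalen-2(1H)-one hydrazone F2. CuBr2 with LiOt-Bu (THF, rt) should convert it to (4aR,5S,8aS)-2,2-dibromo-1,1,4a-trimethyl-5-[(triethylsilyl)oxy]decahydronaphthalene F3. One equivalent of Bu3SnH (Et3B/air, toluene, −78 °C) removes one bromine, and the C3 radical again takes its hydrogen axially; this brings the route back at 16 and bypasses steps 10 to 12.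

Step 9. Facial selectivity may be poor, because the axial silyloxy group on C9 lies on the face from which the hydrogen must reach C5, and a 1,2-acyl shift of the C5 radical toward C4 may compete. The fallback sets out from 12 and replaces radical delivery by hydroxyl-directed delivery. Bu4NF (THF, 0 °C) should give (4aR,5S)-5-hydroxy-1,1,4a-trimethyl-3,4,4a,5,6,7-hexahydronaphthalen-2(1H)-one F4. Hydrogenation with [Ir(cod)(PCy3)(py)]PF6 (H2, CH2Cl2, rt) is steered by the axial C9 hydroxyl to the face anti to the C10 methyl and should give (4aR,5S,8aS)-5-hydroxy-1,1,4a-trimethyloctahydronaphthalen-2(1H)-one F5. Silylation (Et3SiCl, imidazole, DMF) brings the route back at 13.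

**Further compounds**
F1 | step 6 | (1S,5S,9S)-9-(2-iodoethyl)-4,4,9-trimethyl-5-[(trimethylsilyl)oxy]-2-oxabicyclo[3.3.1]nonan-3-one | ICC[C@]1(C)[C@@]2(O[Si](C)(C)C)CCC[C@@H]1OC(=O)C2(C)C
F2 | step 12 | (4aR,5S,8aR)-1,1,4a-trimethyl-5-[(triethylsilyl)oxy]octahydronaphthalen-2(1H)-one hydrazone | CC1(C)C(=NN)CC[C@@]2(C)[C@@H](O[Si](CC)(CC)CC)CCC[C@H]12
F3 | step 12 | (4aR,5S,8aS)-2,2-dibromo-1,1,4a-trimethyl-5-[(triethylsilyl)oxy]decahydronaphthalene | CC1(C)C(Br)(Br)CC[C@@]2(C)[C@@H](O[Si](CC)(CC)CC)CCC[C@H]12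
F4 | step 9 | (4aR,5S)-5-hydroxy-1,1,4a-trimethyl-3,4,4a,5,6,7-hexahydronaphthalen-2(1H)-one | CC1(C)C(=O)CC[C@@]2(C)[C@@H](O)CCC=C12
F5 | step 9 | (4aR,5S,8aS)-5-hydroxy-1,1,4a-trimethyloctahydronaphthalen-2(1H)-one | CC1(C)C(=O)CC[C@@]2(C)[C@@H](O)CCC[C@H]12
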